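The isoflavan is cut at C3–C1'. Ring B carries its C2' and C5' oxygens para to each other, so it is read as a masked 1,4-benzoquinone. Ring C is read as a 2H-chromene whose C3=C4 bond is a styrene pushed by O1 and O7 of ring A. A Ti(IV)–TADDOLate-promoted formal [3+2] cycloaddition joins chromene C3 to the free quinone carbon (future C1'), closes a temporary dihydrofuran (O2'–C4), aromatises ring B and sets C3. The precursor pair is a 7-silyloxy-8-methoxychromene and a 2-methoxy-3-tosyloxyquinone, whose tosylate protects O3' and steers regiochemistry. Hydrogenolysis, double O-methylation and one basic deprotection finish.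

Key step: step 7

Assumption: the (R,R)-TADDOLate is taken to deliver the (6aS,11aS) adduct. Should the sense of induction prove opposite, the equally available (S,S)-ligand is used and nothing else changes.

Step 1
Reactants: 1 1,2,4-trimethoxybenzene
Product: 4 2,3,6-trimethoxyphenol, via aryllithium 2 (not isolated), via dimethyl arylboronate 3 (not isolated)
Conditions: n-BuLi, THF, 0 °C to rt; B(OMe)3, −78 °C to rt; 30% H2O2, AcOH, 0 °C to rt
Reagents that add atoms: n-butyllithium [Li]CCCC (Li of 2), trimethyl borate COB(OC)OC (boron unit of 3), hydrogen peroxide OO (phenol O of 4)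
Why: Cooperative directed ortho-metalation removes the proton flanked by two methoxy groups, and borylation followed by peroxide oxidation (1,2-aryl shift from boron to oxygen) turns the C–Li bond into the oxygen that becomes O3'.

Step 2
Reactants: 4 2,3,6-trimethoxyphenol
Product: 5 2,3,6-trimethoxyphenyl 4-methylbenzenesulfonate
Conditions: TsCl, Et3N, DMAP (cat.), CH2Cl2, 0 °C to rt
Reagents that add atoms: p-toluenesulfonyl chloride Cc1ccc(cc1)S(=O)(=O)Cl
Why: DMAP-assisted sulfonylation of the hindered phenol installs a non-migrating, non-chelating, electron-withdrawing group that should survive Lewis acid, hydrogenation and carbonate.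

Step 3
Reactants: 5 2,3,6-trimethoxyphenyl 4-methylbenzenesulfonate
Product: 6 2-methoxy-3-(tosyloxy)-1,4-benzoquinone
Conditions: (NH4)2Ce(NO3)6, MeCN/H2O, 0 °C
Reagents that add atoms: water O
Why: Cerium(IV) oxidative demethylation of a 1,4-dimethoxyarene removes the only para-related pair of methoxy groups, with water entering at the ipso carbons, and leaves the remaining methoxy group and the sulfonate in place.

Step 4
Reactants: 7 2-methoxyresorcinol (2-methoxybenzene-1,3-diol)
Product: 8 2-methoxy-3-(triisopropylsilyloxy)phenol
Conditions: TIPSCl (1 equiv), imidazole, DMF, 0 °C to rt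
Reagents that add atoms: triisopropylsilyl chloride CC(C)[Si](Cl)(C(C)C)C(C)C
Why: Statistical monosilylation of the symmetric diol with one equivalent of a bulky chlorosilane should give the mono ether, separable from recyclable diol and bis ether, and the silyl ether remains a π-donor and resists hydrogenation.

Step 5
Reactants: 8 2-methoxy-3-(triisopropylsilyloxy)phenol; 9 propargyl bromide
Product: 10 triisopropyl[2-methoxy-3-(prop-2-yn-1-yloxy)phenoxy]silane
Conditions: K2CO3, acetone, reflux
Reagents that add atoms: none
Why: Williamson ether synthesis on the remaining phenol with a reactive propargylic bromide uses carbonate conditions that an aryl TIPS ether tolerates.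

Step 6
Reactants: 10 triisopropyl[2-methoxy-3-(prop-2-yn-1-yloxy)phenoxy]silane
Product: 11 8-methoxy-7-(triisopropylsilyloxy)-2H-chromene
Conditions: Ph3PAuNTf2 (cat.), CH2Cl2, rt
Reagents that add atoms: none
Why: Gold(I)-catalysed 6-endo-dig intramolecular hydroarylation of the aryl propargyl ether closes at the only free ortho carbon, which lies para to the silyloxy donor, and gives the 2H-chromene without heating.

Step 7
Reactants: 11 8-methoxy-7-(triisopropylsilyloxy)-2H-chromene; 6 2-methoxy-3-(tosyloxy)-1,4-benzoquinone
Product: 12 (6aS,11aS)-8-hydroxy-4,9-dimethoxy-3-(triisopropylsilyloxy)-6a,11a-dihydro-6H-benzofuro[3,2-c]chromen-10-yl 4-methylbenzenesulfonate (cis-pterocarpan)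
Conditions: (R,R)-TADDOL, TiCl4/Ti(Oi-Pr)4 (1:1, stoichiometric), CH2Cl2, −78 °C to −20 °C; aq NaHCO3
Reagents that add atoms: none
Why: Titanium chelates the C1 carbonyl and the neighbouring C2 methoxy oxygen of 6, so the unsubstituted C5 (β to that carbonyl, the future C1') becomes the electrophilic site, while the C4 carbonyl is damped as a vinylogous ester and its neighbour, the non-basic tosylate, offers no chelate; this secures the regiochemistry on the quinone. Chromene C3 attacks there because the resulting C4 cation is benzylic and stabilised by O1 (ortho) and O7 (para) of ring A, which secures the regiochemistry on the alkene. The oxygen of the adjacent C4 quinone carbonyl (future O2') captures this cation in a 5-exo-trig closure (the cation written in its C4=C4a quinone-methide form), and tautomerisation aromatises ring B to the phenol. This is the known Lewis acid promoted formal [3+2] cycloaddition of 2-alkoxy-1,4-benzoquinones with styrenes and 2H-chromenes to pterocarpans, in its chiral Ti–TADDOLate version. C6a (C3 of the isoflavan) is set by the TADDOLate aryl groups, which shield one face of the bound quinone and thereby select one enantiotopic face of the C3=C4 bond, and C11a follows because only the cis-fused 6/5 junction can close. Any [2+2] cyclobutane adduct should ionise on warming to the same cation and funnel to 12, and the substituent at quinone C3 blocks the competing [5+2] mode.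

Step 8
Reactants: 12 cis-pterocarpan
Product: 13 (3S)-2',5'-dihydroxy-4',8-dimethoxy-3'-(tosyloxy)-7-(triisopropylsilyloxy)isoflavan
Conditions: H2 (1 atm), 10% Pd/C, EtOH/EtOAc, rt
Reagents that add atoms: none
Why: Catalytic hydrogenolysis of the activated benzylic C11a–O bond is the classical opening of pterocarpans to 2'-hydroxyisoflavans; it erases C11a and leaves C6a untouched as (3S), while the aryl tosylate and silyl ether are inert.

Step 9
Reactants: 13 (3S)-2',5'-dihydroxy-4',8-dimethoxy-3'-(tosyloxy)-7-(triisopropylsilyloxy)isoflavan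
Product: 14 (3S)-2',4',5',8-tetramethoxy-3'-(tosyloxy)-7-(triisopropylsilyloxy)isoflavan
Conditions: MeI (excess), K2CO3, acetone, reflux, Ar
Reagents that add atoms: iodomethane CI
Why: Williamson O-methylation caps both hydroquinone oxygens in one operation, and the sulfonate cannot migrate to the neighbouring O2' phenoxide because in-line attack at sulfur is impossible within so small a ring.

Step 10
Reactants: 14 (3S)-2',4',5',8-tetramethoxy-3'-(tosyloxy)-7-(triisopropylsilyloxy)isoflavan
Product: 15 (3S)-7,3'-dihydroxy-8,2',4',5'-tetramethoxyisoflavan (target)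
Conditions: KOH, t-BuOH/THF/H2O, 70 °C, Ar; then 1 M HCl
Reagents that add atoms: none
Why: Hydroxide attacks silicon of the aryl silyl ether and sulfur of the aryl sulfonate (nucleophilic Si–O and S–O cleavage), so both phenols are released in one step; the bulky alcohol cosolvent avoids an alkylating sulfonate ester, and C3 carries no acidifying group.

Compound list
1 | 1,2,4-trimethoxybenzene | COc1ccc(OC)c(OC)c1 | starting material
2 | (2,3,6-trimethoxyphenyl)lithium | [Li]c1c(OC)ccc(OC)c1OC | intermediate
3 | dimethyl (2,3,6-trimethoxyphenyl)boronate | COB(OC)c1c(OC)ccc(OC)c1OC | intermediate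
4 | 2,3,6-trimethoxyphenol | Oc1c(OC)ccc(OC)c1OC | intermediate
5 | 2,3,6-trimethoxyphenyl 4-methylbenzenesulfonate | COc1ccc(OC)c(OC)c1OS(=O)(=O)c1ccc(C)cc1 | intermediate
6 | 2-methoxy-3-(tosyloxy)-1,4-benzoquinone | COC1=C(OS(=O)(=O)c2ccc(C)cc2)C(=O)C=CC1=O | intermediate
7 | 2-methoxyresorcinol | COc1c(O)cccc1O | starting material
8 | 2-methoxy-3-(triisopropylsilyloxy)phenol | COc1c(O)cccc1O[Si](C(C)C)(C(C)C)C(C)C | intermediate
9 | propargyl bromide | C#CCBr | starting material
10 | triisopropyl[2-methoxy-3-(prop-2-yn-1-yloxy)phenoxy]silane | COc1c(OCC#C)cccc1O[Si](C(C)C)(C(C)C)C(C)C | intermediate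
11 | 8-methoxy-7-(triisopropylsilyloxy)-2H-chromene | COc1c(O[Si](C(C)C)(C(C)C)C(C)C)ccc2C=CCOc12 | intermediate
12 | (6aS,11aS)-8-hydroxy-4,9-dimethoxy-3-(triisopropylsilyloxy)pterocarpan-10-yl tosylate | COc1c(O)cc2c(c1OS(=O)(=O)c1ccc(C)cc1)O[C@@H]1c3ccc(O[Si](C(C)C)(C(C)C)C(C)C)c(OC)c3OC[C@H]21 | intermediate
13 | (3S)-2',5'-dihydroxy-4',8-dimethoxy-3'-(tosyloxy)-7-(triisopropylsilyloxy)isoflavan | COc1c(O)cc([C@H]2COc3c(ccc(O[Si](C(C)C)(C(C)C)C(C)C)c3OC)C2)c(O)c1OS(=O)(=O)c1ccc(C)cc1 | intermediate
14 | (3S)-2',4',5',8-tetramethoxy-3'-(tosyloxy)-7-(triisopropylsilyloxy)isoflavan | COc1cc([C@H]2COc3c(ccc(O[Si](C(C)C)(C(C)C)C(C)C)c3OC)C2)c(OC)c(OS(=O)(=O)c2ccc(C)cc2)c1OC | intermediate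
15 | (3S)-7,3'-dihydroxy-8,2',4',5'-tetramethoxyisoflavan | COc1cc([C@H]2COc3c(ccc(O)c3OC)C2)c(OC)c(O)c1OC | target

Total step count: 10. Longest linear sequence: 7 steps (7 → 8 → 10 → 11 → 12 → 13 → 14 → 15). The quinone branch 1 → 4 → 5 → 6 is equally long up to the key step.

Steps most likely to fail

1. Step 7.
- **Risk:** facial discrimination by the Ti–TADDOLate may be insufficient with this more heavily substituted quinone. The reaction may also stall in the cyclobutane manifold, the quinone may abstract hydride from C2, or the chromene may oligomerise under the Lewis acid.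
- **Fallback (sets out from 11 and 5, returns at 14):** the C3–C1' bond is first made at an sp2 carbon, and the stereocentre is set afterwards by hydrogenation.
  - Addition of bromine to 11 gives the (±)-trans-3,4-dibromochroman F1, and DBU removes HBr to give the 3-bromo-2H-chromene F2.
  - NBS brominates 5 para to the future C4' methoxy group, the tosylate switching off the other free position, to give the aryl bromide F3. Miyaura borylation then gives the pinacol boronate F4.
  - Suzuki–Miyaura coupling of F2 with F4 gives the isoflav-3-ene F5.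
  - Iridium-catalysed asymmetric hydrogenation with a chiral P,N ligand should give 14.

2. Step 3.
- **Risk:** the radical cation may dimerise at the two free ring positions, over-oxidation may occur, or the sulfonate may be lost hydrolytically from the quinone in the acidic aqueous medium.
- **Fallback (sets out from 5, returns at 6):** anodic oxidation of 5 in buffered methanol, a two-electron methoxylation of a 1,4-dimethoxyarene, gives the quinone bis(dimethyl ketal) F6. Brief treatment with dilute aqueous acid in acetone releases 6 under non-oxidising conditions.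

3. Step 9.
- **Risk:** the hydroquinone dianion may be re-oxidised by air, alkylation at the hindered O2' may be incomplete, and the silyl ether may erode under prolonged carbonate treatment.
- **Fallback (sets out from 12, returns at 14):** the hydroquinone is never liberated.
  - The single free phenol of 12 is methylated (MeI, K2CO3) to the 8-O-methyl pterocarpan F7.
  - Hydrogenolysis opens it to the 2'-hydroxyisoflavan F8.
  - The one remaining hindered phenol is methylated under neutral Mitsunobu conditions (MeOH, PPh3, DIAD) to give 14.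

Further compounds
F1 | step 7 | (±)-trans-3,4-dibromo-8-methoxy-7-(triisopropylsilyloxy)chroman (one enantiomer drawn) | COc1c(O[Si](C(C)C)(C(C)C)C(C)C)ccc2c1OC[C@H](Br)[C@H]2Br
F2 | step 7 | 3-bromo-8-methoxy-7-(triisopropylsilyloxy)-2H-chromene | COc1c(O[Si](C(C)C)(C(C)C)C(C)C)ccc2C=C(Br)COc12
F3 | step 7 | 3-bromo-2,5,6-trimethoxyphenyl 4-methylbenzenesulfonate | COc1cc(Br)c(OC)c(OS(=O)(=O)c2ccc(C)cc2)c1OC
F4 | step 7 | 2,5,6-trimethoxy-3-(4,4,5,5-tetramethyl-1,3,2-dioxaborolan-2-yl)phenyl 4-methylbenzenesulfonate | COc1cc(B2OC(C)(C)C(C)(C)O2)c(OC)c(OS(=O)(=O)c2ccc(C)cc2)c1OC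
F5 | step 7 | 2',4',5',8-tetramethoxy-3'-(tosyloxy)-7-(triisopropylsilyloxy)isoflav-3-ene | COc1cc(C2=Cc3ccc(O[Si](C(C)C)(C(C)C)C(C)C)c(OC)c3OC2)c(OC)c(OS(=O)(=O)c2ccc(C)cc2)c1OC
F6 | step 3 | 2,3,3,6,6-pentamethoxycyclohexa-1,4-dien-1-yl 4-methylbenzenesulfonate | COC1=C(OS(=O)(=O)c2ccc(C)cc2)C(OC)(OC)C=CC1(OC)OC
F7 | step 9 | (6aS,11aS)-4,8,9-trimethoxy-3-(triisopropylsilyloxy)pterocarpan-10-yl tosylate | COc1c(OC)cc2c(c1OS(=O)(=O)c1ccc(C)cc1)O[C@@H]1c3ccc(O[Si](C(C)C)(C(C)C)C(C)C)c(OC)c3OC[C@H]21
F8 | step 9 | (3S)-2'-hydroxy-4',5',8-trimethoxy-3'-(tosyloxy)-7-(triisopropylsilyloxy)isoflavan | COc1cc([C@H]2COc3c(ccc(O[Si](C(C)C)(C(C)C)C(C)C)c3OC)C2)c(O)c(OS(=O)(=O)c2ccc(C)cc2)c1OC
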